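The target is disconnected at its spiro-lactone (bond C6–C7′ and the lactone C–O) into a norbornene acid and a eudesmane dienol; the norbornene is traced to an arene. The key step exploits the one-carbon bridge C2, which carries the acetate between the quaternary bridgehead C1 and C3 of the norbornene ring: photolysis of a bicyclo[2.2.2]octene α-diazoketone (diazo carbon on C3, carbonyl on C1) shifts C1 to the diazo carbon, so the dioxygenated two-carbon bridge contracts to C2–CO2H in one operation. The precursor is the methyl acrylate Diels–Alder adduct of a benzosuberane-fused o-quinone monoketal, hydrolysed to the dione and diazotised at the less hindered carbonyl.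

Key step: step 15

Remarks on the chemistry (one line each):
- Labels: norbornene C1 (quaternary bridgehead), C2 (acetoxy bridge), C3 (bridgehead CH), C4(Me)=C5, C6 (spiro carbon), C7 (CH2). In the bicyclo[2.2.2]octenes the oxygenated bridge is Ca (on C3) and Cb (on C1). Eudesmane atoms carry primes, and β is the face of the C10′ methyl.
- The arene is built in the 2-methoxy-5-methylphenol series (methoxy next to the ring-fusion carbon, hydroxyl next to the aromatic CH). An acrylate bonds its ester-bearing carbon to the diene terminus next to the dienone carbonyl, so only this arrangement puts C6 on C3 and the CH2 on C1; the isomeric 2-methoxy-4-methylphenol pattern would give the other regioisomer.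
- The ring-contracted acid is drawn as the C2 epimer with CO2H anti to C4=C5 (expected from kinetic protonation on the alkene face). The target C2 configuration is reached later by equilibrating the derived methyl ketone; either epimer serves.
- tert-Butyldiphenylsilyl ethers protect the seven-ring diol because the α-keto ketal hydrolysis needs aqueous acid.
- Assumption: (R)-DTBM-SEGPHOS gives the R benzylic centre in step 5; the antipodal ligand is used if a model reduction shows the opposite sense.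
- Assumption: boronate 6 is a catalogue compound (otherwise one step from ethyl but-2-ynoate by copper-catalysed borylation).
- The configuration at C6 of the ester and acid intermediates is inconsequential, since C6 is enolised in step 30.

Step 1
Reactants: 1 2-methoxy-5-methylphenol
Product: 2 4-bromo-2-methoxy-5-methylphenol
Conditions: NBS, MeCN, 0 °C
Reagents that add atoms: N-bromosuccinimide, O=C1CCC(=O)N1Br
Why: Electrophilic aromatic bromination should go para to the free hydroxyl, the most activated open position.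

Step 2
Reactants: 2 4-bromo-2-methoxy-5-methylphenol
Product: 3 (4-bromo-2-methoxy-5-methylphenoxy)triisopropylsilane
Conditions: TIPSCl, imidazole, DMF, rt
Reagents that add atoms: chlorotriisopropylsilane, CC(C)[Si](Cl)(C(C)C)C(C)C
Why: Routine O-silylation gives a bulky, non-directing aryl silyl ether that tolerates the organometallic steps.

Step 3
Reactants: 3 (4-bromo-2-methoxy-5-methylphenoxy)triisopropylsilane
Product: 5 (4-bromo-3-iodo-2-methoxy-5-methylphenoxy)triisopropylsilane, via aryllithium 4 (not isolated)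
Conditions: LDA, THF, −78 °C; then I2, −78 °C
Reagents that add atoms: iodine, II
Why: Directed ortho-metalation removes the ring hydrogen flanked by methoxy and bromine (the most acidic site), and iodine quenches the aryllithium at −78 °C before aryne formation can set in.

Step 4
Reactants: 5 (4-bromo-3-iodo-2-methoxy-5-methylphenoxy)triisopropylsilane; 6 ethyl (Z)-3-(4,4,5,5-tetramethyl-1,3,2-dioxaborolan-2-yl)but-2-enoate
Product: 7 ethyl (E)-3-[6-bromo-2-methoxy-5-methyl-3-(triisopropylsilyloxy)phenyl]but-2-enoate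
Conditions: Pd(dppf)Cl2 (cat.), K3PO4, dioxane–H2O, 70 °C
Reagents that add atoms: none
Why: Suzuki–Miyaura coupling is selective for the C–I bond over C–Br and proceeds with retention of alkene geometry, giving the E enoate.

Step 5
Reactants: 7 ethyl (E)-3-[6-bromo-2-methoxy-5-methyl-3-(triisopropylsilyloxy)phenyl]but-2-enoate
Product: 8 ethyl (R)-3-[6-bromo-2-methoxy-5-methyl-3-(triisopropylsilyloxy)phenyl]butanoate
Conditions: Cu(OAc)2 (cat.), (R)-DTBM-SEGPHOS (cat.), (EtO)2MeSiH, t-BuOH, toluene, 0 °C → rt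
Reagents that add atoms: none
Why: CuH-catalysed asymmetric conjugate reduction of a geometrically pure β,β-disubstituted enoate sets the benzylic stereocentre by ligand control and leaves the aryl bromide untouched.

Step 6
Reactants: 8 ethyl (R)-3-[6-bromo-2-methoxy-5-methyl-3-(triisopropylsilyloxy)phenyl]butanoate; 9 tributyl(3-methylbut-2-en-1-yl)stannane
Product: 10 ethyl (R)-3-[2-methoxy-5-methyl-6-(3-methylbut-2-en-1-yl)-3-(triisopropylsilyloxy)phenyl]butanoate
Conditions: Pd(P(t-Bu)3)2 (cat.), dioxane, 90 °C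
Reagents that add atoms: none
Why: Stille coupling with a bulky electron-rich phosphine tolerates the flanked aryl bromide and the ester and should transfer the prenyl group through its α-carbon.

Step 7
Reactants: 10 ethyl (R)-3-[2-methoxy-5-methyl-6-(3-methylbut-2-en-1-yl)-3-(triisopropylsilyloxy)phenyl]butanoate
Product: 11 (R)-3-[2-methoxy-5-methyl-6-(3-methylbut-2-en-1-yl)-3-(triisopropylsilyloxy)phenyl]butanal
Conditions: DIBAL-H (1.1 equiv), CH2Cl2, −78 °C; Rochelle salt
Reagents that add atoms: none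
Why: Partial ester reduction stops at the aldehyde because the tetrahedral aluminium hemiacetal is stable at −78 °C.

Step 8
Reactants: 11 (R)-3-[2-methoxy-5-methyl-6-(3-methylbut-2-en-1-yl)-3-(triisopropylsilyloxy)phenyl]butanal
Product: 12 (5R,7R,8S)-4-methoxy-1,5-dimethyl-8-(prop-1-en-2-yl)-3-(triisopropylsilyloxy)-6,7,8,9-tetrahydro-5H-benzo[7]annulen-7-ol
Conditions: Me2AlCl (1.5 equiv), CH2Cl2, −78 → −20 °C
Reagents that add atoms: none
Why: Intramolecular carbonyl-ene reaction of the prenyl group (bond formation at its inner alkene carbon) closes the seven-membered ring through a chair-like transition state with the benzylic methyl pseudoaxial (away from the ortho methoxy) and the forming C–O and isopropenyl groups pseudoequatorial, which should set the 7,8-trans and 5,7-trans relationships.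

Step 9
Reactants: 12 (5R,7R,8S)-4-methoxy-1,5-dimethyl-8-(prop-1-en-2-yl)-3-(triisopropylsilyloxy)-6,7,8,9-tetrahydro-5H-benzo[7]annulen-7-ol
Product: 13 (5R,7R,8S)-8-(3-hydroxyprop-1-en-2-yl)-4-methoxy-1,5-dimethyl-3-(triisopropylsilyloxy)-6,7,8,9-tetrahydro-5H-benzo[7]annulen-7-ol
Conditions: SeO2 (cat.), t-BuOOH, CH2Cl2, rt
Reagents that add atoms: tert-butyl hydroperoxide, CC(C)(C)OO
Why: Selenium dioxide allylic oxidation (ene reaction then 2,3-shift) hydroxylates the methyl of an isopropenyl group in preference to the tertiary allylic CH.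

Step 10
Reactants: 13 (5R,7R,8S)-8-(3-hydroxyprop-1-en-2-yl)-4-methoxy-1,5-dimethyl-3-(triisopropylsilyloxy)-6,7,8,9-tetrahydro-5H-benzo[7]annulen-7-ol
Product: 14 bis(tert-butyldiphenylsilyl) ether of diol 13
Conditions: TBDPSCl (2.5 equiv), imidazole, DMAP (cat.), DMF, 50 °C
Reagents that add atoms: tert-butyl(chloro)diphenylsilane, CC(C)(C)[Si](Cl)(c1ccccc1)c1ccccc1
Why: Silylation of both alcohols gives acid- and base-robust ethers that mask the future α-methylene lactone as a protected 2-methylene-1,4-diol.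

Step 11
Reactants: 14 bis(tert-butyldiphenylsilyl) ether of diol 13
Product: 15 (5R,7R,8S)-7-(tert-butyldiphenylsilyloxy)-8-[3-(tert-butyldiphenylsilyloxy)prop-1-en-2-yl]-4-methoxy-1,5-dimethyl-6,7,8,9-tetrahydro-5H-benzo[7]annulen-3-ol
Conditions: TBAF (1.05 equiv), AcOH (1.1 equiv), THF, 0 °C
Reagents that add atoms: none
Why: Fluoride cleaves an aryl silyl ether (phenoxide leaving group) far faster than alkyl TBDPS ethers, so the phenol is freed selectively.

Step 12
Reactants: 15 (5R,7R,8S)-7-(tert-butyldiphenylsilyloxy)-8-[3-(tert-butyldiphenylsilyloxy)prop-1-en-2-yl]-4-methoxy-1,5-dimethyl-6,7,8,9-tetrahydro-5H-benzo[7]annulen-3-ol; 16 methyl acrylate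
Product: 18 bicyclo[2.2.2]octenone dimethyl ketal (Ca=O on C3; Cb(OMe)2 on C1; CO2Me on C6 syn to C4=C5), via o-quinone monoketal 17 (not isolated)
Conditions: PhI(OAc)2, MeOH, 0 °C; concentrate; methyl acrylate (20 equiv), BHT, toluene, 90 °C
Reagents that add atoms: methanol, CO
Why: Oxidative dearomatisation of the 2-methoxyphenol gives a non-dimerising quinone monoketal whose Diels–Alder reaction should place the ester-bearing carbon on the terminus next to the carbonyl (C3) and the CH2 on the substituted terminus C1, with the ester endo (syn to C4=C5) and the dienophile on the face away from the pseudoaxial benzylic methyl, which fixes C1, C3 and C6.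

Step 13
Reactants: 18 bicyclo[2.2.2]octenone dimethyl ketal
Product: 19 bicyclo[2.2.2]octene-Ca,Cb-dione
Conditions: 2 M HCl, THF, 50 °C
Reagents that add atoms: water, O
Why: Acid hydrolysis of the α-keto dimethyl ketal is slow but feasible on warming, and the TBDPS ethers, the methyl ester and both alkenes should tolerate dilute aqueous acid.

Step 14
Reactants: 19 bicyclo[2.2.2]octene-Ca,Cb-dione
Product: 21 α-diazoketone (Ca=N2 on C3; Cb=O on C1), via monotosylhydrazone 20 (not isolated)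
Conditions: TsNHNH2 (1.0 equiv), THF, 0 °C → rt; then Et3N, CH2Cl2, rt
Reagents that add atoms: p-toluenesulfonyl hydrazide, Cc1ccc(cc1)S(=O)(=O)NN
Why: The hydrazide condenses at Ca (flanked only by the bridgehead CH) and not at Cb (next to quaternary C1), and base-induced loss of sulfinate (Bamford–Stevens-type) gives the diazo ketone.

Step 15
Reactants: 21 α-diazoketone (Ca=N2 on C3; Cb=O on C1)
Product: 23 norbornene C2 carboxylic acid (CO2H on the one-carbon bridge), via ketene 22 (not isolated)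
Conditions: hν (365 nm), THF–H2O (10:1), NaHCO3, 0 °C
Reagents that add atoms: water, O
Why: Irradiation expels N2 from the diazo ketone, which is locked s-cis in the ring, with concerted 1,2-shift of the C1–Cb bond to the diazo carbon; this forms the C1–C2 bond, leaves Cb as an exocyclic ketene, and water then gives the acid. The closest known reaction type is the photochemical Wolff ring contraction of cyclic α-diazoketones, used to turn bicyclo[2.2.2]octanones into norbornane carboxylic acids. The new five-membered rings (C1–C2–C3–C4–C5 and C1–C2–C3–C6–C7) arise by 1,2-alkyl migration, not by an exo or endo cyclisation. The new stereocentre C2 is set by protonation of the ketene hydrate from the less hindered alkene face, so CO2H is expected syn to C6–C7; this is not decisive because C2 is equilibrated in step 17. The step needs migration of C1 to win over carbene addition to C4=C5 or C–H insertion, which the concerted pathway from the s-cis geometry secures. It also needs the diazo group on the carbon next to C3, which step 14 secures.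

Step 16
Reactants: 23 norbornene C2 carboxylic acid
Product: 25 C2 methyl ketone (acetyl anti to C4=C5), via acid chloride 24 (not isolated)
Conditions: (COCl)2, DMF (cat.), CH2Cl2, 0 °C → rt; evaporate; Me2CuLi, Et2O, −78 °C
Reagents that add atoms: lithium dimethylcuprate, [Li+].C[Cu-]C
Why: Cuprate acylation turns the acid chloride into the methyl ketone at −78 °C without touching the methyl ester or the product ketone.

Step 17
Reactants: 25 C2 methyl ketone (acetyl anti to C4=C5)
Product: 26 C2-epimeric methyl ketone (acetyl syn to C4=C5)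
Conditions: DBU, toluene, 60 °C
Reagents that add atoms: none
Why: Enolisation of the ketone (but not the ester) equilibrates C2 to the epimer with the acetyl over the C4=C5 π bond, away from the exo hydrogens on C6 and C7, which is the configuration of the target.

Step 18
Reactants: 26 C2-epimeric methyl ketone (acetyl syn to C4=C5)
Product: 27 keto acid (CO2H on C6)
Conditions: LiOH, THF–MeOH–H2O, 50 °C; then 1 M HCl to pH 3
Reagents that add atoms: lithium hydroxide, [Li+].[OH-]
Why: Saponification of the methyl ester leaves the silyl ethers and the already equilibrated acetyl group intact.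

Step 19
Reactants: 28 (S)-Wieland–Miescher ketone
Product: 29 1′β-hydroxy enone (C1′ alcohol cis to the angular methyl)
Conditions: NaBH4 (0.3 equiv), EtOH, −10 °C
Reagents that add atoms: none
Why: Borohydride reduces the saturated ketone chemoselectively, with hydride delivered anti to the angular methyl so that the hydroxyl ends up cis to it.

Step 20
Reactants: 29 1′β-hydroxy enone
Product: 30 C7′ ethylene ketal with the alkene moved to C4′=C5′
Conditions: ethylene glycol, p-TsOH (cat.), benzene, reflux (Dean–Stark)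
Reagents that add atoms: ethylene glycol, OCCO
Why: Ketalisation of the enone proceeds through the dienol ether and gives the thermodynamic β,γ-unsaturated ketal, as in the steroid series.

Step 21
Reactants: 30 C7′ ethylene ketal with C4′=C5′
Product: 31 1′β-TBS ether of 30
Conditions: TBSCl, imidazole, DMF, rt
Reagents that add atoms: tert-butyl(chloro)dimethylsilane, CC(C)(C)[Si](C)(C)Cl
Why: Routine silylation protects the secondary alcohol for the base and organometallic steps.

Step 22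
Reactants: 31 1′β-TBS ether
Product: 32 4′α,5′α-epoxide
Conditions: mCPBA, NaHCO3, CH2Cl2, 0 °C
Reagents that add atoms: 3-chloroperbenzoic acid, OOC(=O)c1cccc(Cl)c1
Why: Peracid epoxidation should occur mainly on the α face, opposite the angular methyl and the C1′ silyloxy group.

Step 23
Reactants: 32 4′α,5′α-epoxide
Product: 33 4′β-methyl-5′α-ol
Conditions: MeMgBr (excess), THF, reflux
Reagents that add atoms: methylmagnesium bromide, C[Mg]Br
Why: Trans-diaxial epoxide opening at the secondary carbon C4′ delivers methyl from the β face (the classical route to axial methyl next to a ring-fusion carbinol), and the ketal is inert to the Grignard reagent.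

Step 24
Reactants: 33 4′β-methyl-5′α-ol
Product: 35 4′β-methyl enone (C5′=C6′–C7′=O), via hydroxy ketone 34 (not isolated)
Conditions: PPTS, acetone–H2O, 50 °C; then 0.1 M NaOH, MeOH, 0 °C
Reagents that add atoms: water, O
Why: Mild deketalisation followed by base-mediated E1cB loss of the β-hydroxyl gives the conjugated enone while keeping the axial 4′β-methyl, which stronger acid would epimerise.

Step 25
Reactants: 35 4′β-methyl enone
Product: 37 cross-conjugated dienone (C5′=C6′ and C8′=C9′), via silyl dienol ether 36 (not isolated)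
Conditions: LDA, THF, −78 °C; TMSCl; then Pd(OAc)2 (1.1 equiv), MeCN, rt
Reagents that add atoms: none
Why: Kinetic deprotonation at C8′ and Saegusa–Ito oxidation of the silyl enol ether introduce the C8′=C9′ alkene without enolising toward C4′.

Step 26
Reactants: 37 cross-conjugated dienone
Product: 38 8′α,9′α-epoxy enone
Conditions: 30% H2O2, NaOH, MeOH, 0 °C
Reagents that add atoms: hydrogen peroxide, OO
Why: Nucleophilic epoxidation attacks the less substituted enone alkene at C9′ from the face opposite the angular methyl.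

Step 27
Reactants: 38 8′α,9′α-epoxy enone
Product: 39 9′α-hydroxy-5′,7′-diene
Conditions: N2H4·H2O, AcOH (cat.), MeOH, 0 °C → rt
Reagents that add atoms: none
Why: Wharton transposition of the epoxy ketone hydrazone loses N2 and gives the allylic alcohol at C9′ with the new C7′=C8′ alkene.

Step 28
Reactants: 39 9′α-hydroxy-5′,7′-diene
Product: 41 9′β-hydroxy-5′,7′-diene, via dienone 40 (not isolated)
Conditions: MnO2, CH2Cl2, rt; filter; CeCl3·7H2O, NaBH4, MeOH, −78 °C
Reagents that add atoms: none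
Why: Allylic oxidation and immediate Luche 1,2-reduction invert C9′, because hydride adds anti to the methyl on the adjacent quaternary carbon and leaves the hydroxyl cis to it.

Step 29
Reactants: 27 keto acid (CO2H on C6); 41 9′β-hydroxy-5′,7′-diene
Product: 43 C9′ allylic ester of acid 27, via acid chloride 42 (not isolated)
Conditions: 27, (COCl)2, DMF (cat.), CH2Cl2, 0 °C → rt, evaporate; 41, LiHMDS, THF, −78 °C; combine, −78 → 0 °C
Reagents that add atoms: none
Why: Acylation of a preformed lithium alkoxide by an acid chloride is the standard way to esterify a hindered neopentylic alcohol with a hindered acid.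

Step 30
Reactants: 43 C9′ allylic ester
Product: 46 rearranged acid (quaternary C6 bonded to C7′; C8′=C9′ and C5′=C6′ retained), via bis-silyl ketene acetal 44 (not isolated), via silyl ester 45 (not isolated)
Conditions: TMSCl–Et3N, LDA (4 equiv), THF, −78 °C; then 60 °C; then 1 M HCl, THF, rt
Reagents that add atoms: none
Why: Ireland–Claisen rearrangement of the silyl ketene acetal (the methyl ketone is carried as its silyl enol ether and returned on work-up) forms C6–C7′ on the exo face of the norbornene, which places the carboxyl endo, and transfers chirality suprafacially from the C9′β oxygen to the β face of C7′.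

Step 31
Reactants: 46 rearranged acid
Product: 47 9′α-iodo spiro-lactone (lactone oxygen on C8′β)
Conditions: I2, NaHCO3, MeCN, 0 °C → rt, dark
Reagents that add atoms: iodine, II
Why: Iodolactonisation by 5-exo anti addition closes the cis-fused γ-lactone at C8′ with iodine axial on C9′α; closure at C6′ would meet both the C4′β and C10′β methyls, and reversibility of the addition should favour the C8′ lactone.

Step 32
Reactants: 47 9′α-iodo spiro-lactone
Product: 48 spiro-lactone methyl ketone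
Conditions: Bu3SnH, AIBN (cat.), benzene, 80 °C
Reagents that add atoms: none
Why: Radical deiodination removes the secondary iodide without touching lactone, ketone or alkenes.

Step 33
Reactants: 48 spiro-lactone methyl ketone
Product: 49 C2 acetate
Conditions: Me3SiOOSiMe3, TMSOTf (cat.), CH2Cl2, −40 °C
Reagents that add atoms: bis(trimethylsilyl) peroxide, C[Si](C)(C)OO[Si](C)(C)C
Why: Baeyer–Villiger oxidation with the silyl peroxide, which does not epoxidise alkenes, inserts oxygen with migration of the secondary C2 over methyl and with retention, so the acetate stays syn to C4=C5.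

Step 34
Reactants: 49 C2 acetate
Product: 50 triol (free C1′ hydroxyl, seven-ring hydroxyl and allylic CH2OH)
Conditions: HF·pyridine, pyridine, THF, 0 → 40 °C
Reagents that add atoms: none
Why: Buffered fluoride removes the two TBDPS ethers and the TBS ether while leaving the acetate and the spiro-lactone.

Step 35
Reactants: 50 triol
Product: 53 target, via hydroxy enal 51 (not isolated), via lactol 52 (not isolated)
Conditions: MnO2 (excess), CH2Cl2, rt
Reagents that add atoms: none
Why: Manganese dioxide oxidises only the allylic primary alcohol; the enal is trapped by the neighbouring ring hydroxyl as a lactol, and this is oxidised on to the trans-fused α-methylene-γ-butyrolactone while the unactivated C1′ alcohol is untouched.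

Compound list
1 | 2-methoxy-5-methylphenol | Cc1ccc(OC)c(O)c1 | starting material
2 | 4-bromo-2-methoxy-5-methylphenol | Cc1cc(O)c(OC)cc1Br | intermediate
3 | (4-bromo-2-methoxy-5-methylphenoxy)triisopropylsilane | Cc1cc(O[Si](C(C)C)(C(C)C)C(C)C)c(OC)cc1Br | intermediate
4 | aryllithium (lithium between methoxy and bromine) | Cc1cc(O[Si](C(C)C)(C(C)C)C(C)C)c(OC)c([Li])c1Br | intermediate
5 | (4-bromo-3-iodo-2-methoxy-5-methylphenoxy)triisopropylsilane | Cc1cc(O[Si](C(C)C)(C(C)C)C(C)C)c(OC)c(I)c1Br | intermediate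
6 | ethyl (Z)-3-(4,4,5,5-tetramethyl-1,3,2-dioxaborolan-2-yl)but-2-enoate | CCOC(=O)/C=C(/B1OC(C)(C)C(C)(C)O1)C | starting material
7 | ethyl (E)-3-[6-bromo-2-methoxy-5-methyl-3-(triisopropylsilyloxy)phenyl]but-2-enoate | CCOC(=O)/C=C(/c1c(OC)c(O[Si](C(C)C)(C(C)C)C(C)C)cc(C)c1Br)C | intermediate
8 | ethyl (R)-3-[6-bromo-2-methoxy-5-methyl-3-(triisopropylsilyloxy)phenyl]butanoate | CCOC(=O)C[C@@H](C)c1c(OC)c(O[Si](C(C)C)(C(C)C)C(C)C)cc(C)c1Br | intermediate
9 | tributyl(3-methylbut-2-en-1-yl)stannane | CCCC[Sn](CCCC)(CCCC)CC=C(C)C | starting material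
10 | ethyl (R)-3-[2-methoxy-5-methyl-6-(3-methylbut-2-en-1-yl)-3-(triisopropylsilyloxy)phenyl]butanoate | CCOC(=O)C[C@@H](C)c1c(OC)c(O[Si](C(C)C)(C(C)C)C(C)C)cc(C)c1CC=C(C)C | intermediate
11 | (R)-3-[2-methoxy-5-methyl-6-(3-methylbut-2-en-1-yl)-3-(triisopropylsilyloxy)phenyl]butanal | O=CC[C@@H](C)c1c(OC)c(O[Si](C(C)C)(C(C)C)C(C)C)cc(C)c1CC=C(C)C | intermediate
12 | (5R,7R,8S)-4-methoxy-1,5-dimethyl-8-(prop-1-en-2-yl)-3-(triisopropylsilyloxy)-6,7,8,9-tetrahydro-5H-benzo[7]annulen-7-ol | O[C@@H]2C[C@@H](C)c3c(OC)c(O[Si](C(C)C)(C(C)C)C(C)C)cc(C)c3C[C@H]2C(C)=C | intermediate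
13 | (5R,7R,8S)-8-(3-hydroxyprop-1-en-2-yl)-4-methoxy-1,5-dimethyl-3-(triisopropylsilyloxy)-6,7,8,9-tetrahydro-5H-benzo[7]annulen-7-ol | O[C@@H]2C[C@@H](C)c3c(OC)c(O[Si](C(C)C)(C(C)C)C(C)C)cc(C)c3C[C@H]2C(=C)CO | intermediate
14 | bis(tert-butyldiphenylsilyl) ether of 13 | CC(C)(C)[Si](c1ccccc1)(c1ccccc1)O[C@@H]2C[C@@H](C)c3c(OC)c(O[Si](C(C)C)(C(C)C)C(C)C)cc(C)c3C[C@H]2C(=C)CO[Si](c1ccccc1)(c1ccccc1)C(C)(C)C | intermediate
15 | (5R,7R,8S)-7-(tert-butyldiphenylsilyloxy)-8-[3-(tert-butyldiphenylsilyloxy)prop-1-en-2-yl]-4-methoxy-1,5-dimethyl-6,7,8,9-tetrahydro-5H-benzo[7]annulen-3-ol | CC(C)(C)[Si](c1ccccc1)(c1ccccc1)O[C@@H]2C[C@@H](C)c3c(OC)c(O)cc(C)c3C[C@H]2C(=C)CO[Si](c1ccccc1)(c1ccccc1)C(C)(C)C | intermediate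
16 | methyl acrylate | C=CC(=O)OC | starting material
17 | o-quinone monoketal (4,4-dimethoxy dienone of 15) | CC(C)(C)[Si](c1ccccc1)(c1ccccc1)O[C@@H]2C[C@@H](C)C3=C(C[C@H]2C(=C)CO[Si](c1ccccc1)(c1ccccc1)C(C)(C)C)C(C)=CC(=O)C3(OC)OC | intermediate
18 | bicyclo[2.2.2]octenone dimethyl ketal (Ca=O, Cb(OMe)2, endo CO2Me on C6) | CC(C)(C)[Si](c1ccccc1)(c1ccccc1)O[C@@H]2C[C@@H](C)[C@]34C[C@H](C(=O)OC)[C@H](C(C)=C3C[C@H]2C(=C)CO[Si](c1ccccc1)(c1ccccc1)C(C)(C)C)C(=O)C4(OC)OC | intermediate
19 | bicyclo[2.2.2]octene-Ca,Cb-dione | CC(C)(C)[Si](c1ccccc1)(c1ccccc1)O[C@@H]2C[C@@H](C)[C@]34C[C@H](C(=O)OC)[C@H](C(C)=C3C[C@H]2C(=C)CO[Si](c1ccccc1)(c1ccccc1)C(C)(C)C)C(=O)C4=O | intermediate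
20 | Ca monotosylhydrazone of 19 | CC(C)(C)[Si](c1ccccc1)(c1ccccc1)O[C@@H]2C[C@@H](C)[C@]34C[C@H](C(=O)OC)[C@H](C(C)=C3C[C@H]2C(=C)CO[Si](c1ccccc1)(c1ccccc1)C(C)(C)C)C(=NNS(=O)(=O)c1ccc(C)cc1)C4=O | intermediate
21 | bicyclo[2.2.2]octene α-diazoketone (Ca=N2 on C3, Cb=O on C1) | CC(C)(C)[Si](c1ccccc1)(c1ccccc1)O[C@@H]2C[C@@H](C)[C@]34C[C@H](C(=O)OC)[C@H](C(C)=C3C[C@H]2C(=C)CO[Si](c1ccccc1)(c1ccccc1)C(C)(C)C)C(=[N+]=[N-])C4=O | intermediate
22 | norbornene C2 ketene | CC(C)(C)[Si](c1ccccc1)(c1ccccc1)O[C@@H]2C[C@@H](C)[C@]34C[C@H](C(=O)OC)[C@H](C(C)=C3C[C@H]2C(=C)CO[Si](c1ccccc1)(c1ccccc1)C(C)(C)C)C4=C=O | intermediate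
23 | norbornene C2 carboxylic acid (CO2H anti to C4=C5) | CC(C)(C)[Si](c1ccccc1)(c1ccccc1)O[C@@H]2C[C@@H](C)[C@]34C[C@H](C(=O)OC)[C@H](C(C)=C3C[C@H]2C(=C)CO[Si](c1ccccc1)(c1ccccc1)C(C)(C)C)[C@H]4C(=O)O | intermediate
24 | C2 acid chloride | CC(C)(C)[Si](c1ccccc1)(c1ccccc1)O[C@@H]2C[C@@H](C)[C@]34C[C@H](C(=O)OC)[C@H](C(C)=C3C[C@H]2C(=C)CO[Si](c1ccccc1)(c1ccccc1)C(C)(C)C)[C@H]4C(=O)Cl | intermediate
25 | C2 methyl ketone (acetyl anti to C4=C5) | CC(C)(C)[Si](c1ccccc1)(c1ccccc1)O[C@@H]2C[C@@H](C)[C@]34C[C@H](C(=O)OC)[C@H](C(C)=C3C[C@H]2C(=C)CO[Si](c1ccccc1)(c1ccccc1)C(C)(C)C)[C@H]4C(C)=O | intermediate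
26 | C2 methyl ketone (acetyl syn to C4=C5) | CC(C)(C)[Si](c1ccccc1)(c1ccccc1)O[C@@H]2C[C@@H](C)[C@]34C[C@H](C(=O)OC)[C@H](C(C)=C3C[C@H]2C(=C)CO[Si](c1ccccc1)(c1ccccc1)C(C)(C)C)[C@@H]4C(C)=O | intermediate
27 | keto acid (CO2H on C6) | CC(C)(C)[Si](c1ccccc1)(c1ccccc1)O[C@@H]2C[C@@H](C)[C@]34C[C@H](C(=O)O)[C@H](C(C)=C3C[C@H]2C(=C)CO[Si](c1ccccc1)(c1ccccc1)C(C)(C)C)[C@@H]4C(C)=O | intermediate
28 | (S)-Wieland–Miescher ketone | C[C@]12CCC(=O)C=C1CCCC2=O | starting material
29 | 1′β-hydroxy enone | O[C@H]1CCCC2=CC(=O)CC[C@]12C | intermediate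
30 | C7′ ethylene ketal with C4′=C5′ | O[C@H]1CCC=C2CC3(OCCO3)CC[C@]12C | intermediate
31 | 1′β-TBS ether of 30 | CC(C)(C)[Si](C)(C)O[C@H]1CCC=C2CC3(OCCO3)CC[C@]12C | intermediate
32 | 4′α,5′α-epoxide | CC(C)(C)[Si](C)(C)O[C@H]1CC[C@@H]2O[C@@]23CC4(OCCO4)CC[C@]13C | intermediate
33 | 4′β-methyl-5′α-ol ketal | CC(C)(C)[Si](C)(C)O[C@H]1CC[C@@H](C)[C@@]2(O)CC3(OCCO3)CC[C@]12C | intermediate
34 | 5′α-hydroxy-4′β-methyl C7′ ketone | CC(C)(C)[Si](C)(C)O[C@H]1CC[C@@H](C)[C@@]2(O)CC(=O)CC[C@]12C | intermediate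
35 | 4′β-methyl enone | CC(C)(C)[Si](C)(C)O[C@H]1CC[C@@H](C)C2=CC(=O)CC[C@]12C | intermediate
36 | C7′ trimethylsilyl dienol ether (C7′=C8′) | CC(C)(C)[Si](C)(C)O[C@H]1CC[C@@H](C)C2=CC(O[Si](C)(C)C)=CC[C@]12C | intermediate
37 | cross-conjugated dienone | CC(C)(C)[Si](C)(C)O[C@H]1CC[C@@H](C)C2=CC(=O)C=C[C@]12C | intermediate
38 | 8′α,9′α-epoxy enone | CC(C)(C)[Si](C)(C)O[C@H]1CC[C@@H](C)C2=CC(=O)[C@@H]3O[C@@H]3[C@]12C | intermediate
39 | 9′α-hydroxy-5′,7′-diene | CC(C)(C)[Si](C)(C)O[C@H]1CC[C@@H](C)C2=CC=C[C@H](O)[C@]12C | intermediate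
40 | 5′,7′-dien-9′-one | CC(C)(C)[Si](C)(C)O[C@H]1CC[C@@H](C)C2=CC=CC(=O)[C@]12C | intermediate
41 | 9′β-hydroxy-5′,7′-diene | CC(C)(C)[Si](C)(C)O[C@H]1CC[C@@H](C)C2=CC=C[C@@H](O)[C@]12C | intermediate
42 | C6 acid chloride of 27 | CC(C)(C)[Si](c1ccccc1)(c1ccccc1)O[C@@H]2C[C@@H](C)[C@]34C[C@H](C(=O)Cl)[C@H](C(C)=C3C[C@H]2C(=C)CO[Si](c1ccccc1)(c1ccccc1)C(C)(C)C)[C@@H]4C(C)=O | intermediate
43 | C9′ allylic ester of 27 with 41 | CC(C)(C)[Si](c1ccccc1)(c1ccccc1)O[C@@H]2C[C@@H](C)[C@]34C[C@H](C(=O)O[C@@H]9C=CC=C%10[C@H](C)CC[C@H](O[Si](C)(C)C(C)(C)C)[C@@]9%10C)[C@H](C(C)=C3C[C@H]2C(=C)CO[Si](c1ccccc1)(c1ccccc1)C(C)(C)C)[C@@H]4C(C)=O | intermediate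
44 | trimethylsilyl ketene acetal at C6 with the acetyl as trimethylsilyl enol ether | CC(C)(C)[Si](c1ccccc1)(c1ccccc1)O[C@@H]2C[C@@H](C)[C@]34CC(=C(O[Si](C)(C)C)O[C@@H]9C=CC=C%10[C@H](C)CC[C@H](O[Si](C)(C)C(C)(C)C)[C@@]9%10C)[C@H](C(C)=C3C[C@H]2C(=C)CO[Si](c1ccccc1)(c1ccccc1)C(C)(C)C)[C@@H]4C(=C)O[Si](C)(C)C | intermediate
45 | rearranged trimethylsilyl ester (enol ether still silylated) | CC(C)(C)[Si](c1ccccc1)(c1ccccc1)O[C@@H]2C[C@@H](C)[C@]34C[C@@](C(=O)O[Si](C)(C)C)([C@H]9C=C[C@]%10(C)[C@@H](O[Si](C)(C)C(C)(C)C)CC[C@@H](C)C%10=C9)[C@H](C(C)=C3C[C@H]2C(=C)CO[Si](c1ccccc1)(c1ccccc1)C(C)(C)C)[C@@H]4C(=C)O[Si](C)(C)C | intermediate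
46 | rearranged acid (C6–C7′ bond; C5′=C6′ and C8′=C9′) | CC(C)(C)[Si](c1ccccc1)(c1ccccc1)O[C@@H]2C[C@@H](C)[C@]34C[C@@](C(=O)O)([C@H]9C=C[C@]%10(C)[C@@H](O[Si](C)(C)C(C)(C)C)CC[C@@H](C)C%10=C9)[C@H](C(C)=C3C[C@H]2C(=C)CO[Si](c1ccccc1)(c1ccccc1)C(C)(C)C)[C@@H]4C(C)=O | intermediate
47 | 9′α-iodo spiro-lactone | CC(C)(C)[Si](c1ccccc1)(c1ccccc1)O[C@@H]2C[C@@H](C)[C@]34C[C@]5(C(=O)O[C@H]6[C@H](I)[C@@]7(C)C(=C[C@H]65)[C@H](C)CC[C@@H]7O[Si](C)(C)C(C)(C)C)[C@H](C(C)=C3C[C@H]2C(=C)CO[Si](c1ccccc1)(c1ccccc1)C(C)(C)C)[C@@H]4C(C)=O | intermediate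
48 | spiro-lactone methyl ketone | CC(C)(C)[Si](c1ccccc1)(c1ccccc1)O[C@@H]2C[C@@H](C)[C@]34C[C@]5(C(=O)O[C@H]6C[C@@]7(C)C(=C[C@H]65)[C@H](C)CC[C@@H]7O[Si](C)(C)C(C)(C)C)[C@H](C(C)=C3C[C@H]2C(=C)CO[Si](c1ccccc1)(c1ccccc1)C(C)(C)C)[C@@H]4C(C)=O | intermediate
49 | spiro-lactone C2 acetate (silylated) | CC(C)(C)[Si](c1ccccc1)(c1ccccc1)O[C@@H]2C[C@@H](C)[C@]34C[C@]5(C(=O)O[C@H]6C[C@@]7(C)C(=C[C@H]65)[C@H](C)CC[C@@H]7O[Si](C)(C)C(C)(C)C)[C@H](C(C)=C3C[C@H]2C(=C)CO[Si](c1ccccc1)(c1ccccc1)C(C)(C)C)[C@@H]4OC(C)=O | intermediate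
50 | triol acetate | O[C@@H]2C[C@@H](C)[C@]34C[C@]5(C(=O)O[C@H]6C[C@@]7(C)C(=C[C@H]65)[C@H](C)CC[C@@H]7O)[C@H](C(C)=C3C[C@H]2C(=C)CO)[C@@H]4OC(C)=O | intermediate
51 | hydroxy enal | O[C@@H]2C[C@@H](C)[C@]34C[C@]5(C(=O)O[C@H]6C[C@@]7(C)C(=C[C@H]65)[C@H](C)CC[C@@H]7O)[C@H](C(C)=C3C[C@H]2C(=C)C=O)[C@@H]4OC(C)=O | intermediate
52 | α-methylene lactol | C=C1C(O)O[C@@H]2C[C@@H](C)[C@]34C[C@]5(C(=O)O[C@H]6C[C@@]7(C)C(=C[C@H]65)[C@H](C)CC[C@@H]7O)[C@H](C(C)=C3C[C@@H]12)[C@@H]4OC(C)=O | intermediate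
53 | target | C=C1C(=O)O[C@@H]2C[C@@H](C)[C@]34C[C@]5(C(=O)O[C@H]6C[C@@]7(C)C(=C[C@H]65)[C@H](C)CC[C@@H]7O)[C@H](C(C)=C3C[C@@H]12)[C@@H]4OC(C)=O | target

Total step count: 35. Longest linear sequence: 25 steps (steps 1–18 and 29–35); steps 19–28 form the eudesmane branch.

Steps most likely to fail:

Step 31. Iodonium formation may occur at the more electron-rich C5′=C6′ alkene, with lactonisation to C6′ instead of C8′. The fallback sets out from acid 46. Hg(OCOCF3)2 in MeCN, then aqueous NaCl, should cyclise only at C8′, because mercury avoids the fully substituted C5′, and gives the chloromercurio lactone F6. Bu3SnH with AIBN then demercurates it and returns to 48, so the iodide 47 is bypassed.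

Step 12. The cycloaddition may be slow at the fully substituted, ketal-flanked terminus C1, so that the quinone monoketal decomposes before it is trapped. The fallback sets out from phenol 15. After the same PhI(OAc)2/MeOH oxidation, the more electrophilic acrolein (same orientation rules, 40–60 °C) should give the aldehyde adduct F4. Pinnick oxidation (NaClO2, NaH2PO4, 2-methylbut-2-ene) gives the acid F5, and TMSCHN2 in MeOH–toluene returns to 18.

Step 8. The ene closure of the seven-membered ring may stall or run with poor control of the two new stereocentres, giving proton-loss isomers or the cis alcohol. The fallback sets out from ester 10. SeO2/t-BuOOH oxidises the E methyl of the prenyl group to the allylic alcohol F1. CBr4/PPh3 gives the allylic bromide F2, and DIBAL-H at −78 °C gives the bromo aldehyde F3. CrCl2 in THF then closes the ring by intramolecular Nozaki–Hiyama–Kishi allylation (γ-attack through a chair transition state, anti selective) and returns to 12.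

Further compounds
F1 | step 8 | ethyl (R)-3-[6-((E)-4-hydroxy-3-methylbut-2-en-1-yl)-2-methoxy-5-methyl-3-(triisopropylsilyloxy)phenyl]butanoate | CCOC(=O)C[C@@H](C)c1c(OC)c(O[Si](C(C)C)(C(C)C)C(C)C)cc(C)c1C/C=C(\C)CO
F2 | step 8 | ethyl (R)-3-[6-((E)-4-bromo-3-methylbut-2-en-1-yl)-2-methoxy-5-methyl-3-(triisopropylsilyloxy)phenyl]butanoate | CCOC(=O)C[C@@H](C)c1c(OC)c(O[Si](C(C)C)(C(C)C)C(C)C)cc(C)c1C/C=C(\C)CBr
F3 | step 8 | (R)-3-[6-((E)-4-bromo-3-methylbut-2-en-1-yl)-2-methoxy-5-methyl-3-(triisopropylsilyloxy)phenyl]butanal | O=CC[C@@H](C)c1c(OC)c(O[Si](C(C)C)(C(C)C)C(C)C)cc(C)c1C/C=C(\C)CBr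
F4 | step 12 | bicyclo[2.2.2]octenone dimethyl ketal with endo CHO on C6 | CC(C)(C)[Si](c1ccccc1)(c1ccccc1)O[C@@H]2C[C@@H](C)[C@]34C[C@H](C=O)[C@H](C(C)=C3C[C@H]2C(=C)CO[Si](c1ccccc1)(c1ccccc1)C(C)(C)C)C(=O)C4(OC)OC
F5 | step 12 | bicyclo[2.2.2]octenone dimethyl ketal with endo CO2H on C6 | CC(C)(C)[Si](c1ccccc1)(c1ccccc1)O[C@@H]2C[C@@H](C)[C@]34C[C@H](C(=O)O)[C@H](C(C)=C3C[C@H]2C(=C)CO[Si](c1ccccc1)(c1ccccc1)C(C)(C)C)C(=O)C4(OC)OC
F6 | step 31 | 9′α-chloromercurio spiro-lactone | CC(C)(C)[Si](c1ccccc1)(c1ccccc1)O[C@@H]2C[C@@H](C)[C@]34C[C@]5(C(=O)O[C@H]6[C@H]([Hg]Cl)[C@@]7(C)C(=C[C@H]65)[C@H](C)CC[C@@H]7O[Si](C)(C)C(C)(C)C)[C@H](C(C)=C3C[C@H]2C(=C)CO[Si](c1ccccc1)(c1ccccc1)C(C)(C)C)[C@@H]4C(C)=O
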